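(The constants used here are assumed.)

You read this flask at 12 d, and the thing to settle at that moment is whether the count of half-lives has used up the substrate or something has halted it first.

substrate 0.80 M; solid reagent 2.00 equiv; free catalyst 0.17 mol%; time 12 d

    solid reagent ⇌ partner, rate k1*(cs1 - [partner]) while solid is left; crystals form when [partner] > cs1 (cs1 = 0.76 M, k1 = 0.055 h⁻¹)
    substrate + partner ⇌ isomer of the product (K2 = 62 M⁻¹, k2 = 0.38 M⁻¹ h⁻¹)
    target + free catalyst ⇌ isomer of the product + free catalyst, rate k3*[free catalyst]*[target] forward; the back reaction follows from the equilibrium constant (k3 = 62 M⁻¹ h⁻¹)
    2 free catalyst → spent catalyst (k4 = 34 M⁻¹ h⁻¹)
    partner → decomposition product (k5 = 9.1 × 10⁻⁵ h⁻¹)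
    substrate + partner ⇌ target (K6 = 0.71 M⁻¹, k6 = 0.72 M⁻¹ h⁻¹)

1. why nothing more happens at 12 d, or that something still does (for what has run out or reacted, a solid counts together with what of it has only dissolved) (the partner has run out first / it is still moving / all of the substrate has reacted / forward and back rates have come level / no working catalyst is left)
2. share of the substrate used up at 12 d
3. isomer of the product at 12 d, in percent of the substrate charged

- two of one species on the left: rate k times its square, two consumed each time
- solid reagent is a solid; its amount is given per volume of the solution
- at the start none of the solid reagent is in solution
- the reaction counts as stopped when no species that holds the substrate changes by six tenths of a point or more over the second half of the time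
- run time (flask): 12 d

The bench rule says a reaction is over after 5 half-lives, so count them. The partner is not at its solubility, 0.76 M, from the start, since it must first dissolve and the substrate takes it up, but it can climb there later, and the charge allows this: 1.60 M of solid reagent covers 0.80 M for the substrate and 0.76 M in solution, with 0.0400 M to spare. With the partner at that level, the substrate goes to the isomer of the product in a pseudo-first-order way, with a forward half-life by this step of 2.40 h. The dissolving is slower, with a half-life of 12.6 h, but even with the two added, 19.2 half-lives fit into the run, more than the rule asks, so the rule calls the reaction finished.

The rule counts the forward step, though, and this step runs back as well, so the rule stops working at a ratio. Forward against back, the two pseudo-first-order constants stand as K2 times the partner's concentration, which here is 47.1. Call this the holding ratio: the isomer of the product per substrate at which the two directions level. Halving stops paying after 5.56 half-lives, fewer than fit. I therefore commit to forward and back rates have come level. With target at K6 times the partner per substrate, that gives a conversion of 97.9% and an isomer yield of 96.8%.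

The forecast gave forward and back rates have come level, with 97.9% (97.5% to 98.3%) and 96.8% (96.2% to 97.3%), holding that “the mixture reaches equilibrium well before” the time of reading. The simulation gives forward and back rates have come level, with 97.9% and 96.8%.

In this flask at 12.0 d, the relaxation half-life of substrate + partner and the isomer of the product by that step alone, both ways together, is 0.0960 d, far shorter than the run of 12 d, and with the partner at 0.759 M the isomer of the product stands to substrate as 47.0 to one, against a holding ratio of 47.1. In the neighbour flask with 0.20 M of substrate, the partner ends at 0.209 M, which makes the holding ratio 12.9 and the substrate left 7.10%, against 7.09% in the simulation.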